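**Strategy**

Everything rests on closing ring C last by joining the unsubstituted C3 methylene to the C4 carbonyl carbon. Because C4 sits on ring A (C4a) ortho to the ether oxygen O1 (C8a), and C2 carries only O1, ring B and hydrogen, C2=C3 can be carried as an achiral 1-arylvinyl ether and C4 as an aldehyde. A rhodium-catalysed asymmetric intramolecular hydroacylation of this fully decorated 2-(1-arylvinyloxy)benzaldehyde forms the C3–C4 bond, closes ring C and sets the C2 stereocentre in one atom-economical, redox-neutral operation. The hexasubstituted ring A is built on the vinyl ether by three successive directed ortho-lithiations; the side-chain carbinol comes from a Sharpless epoxide.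

Key step: step 9

Remark: positions are named by flavanone numbering (O1, C2, C3, C4, C4a, C5 to C8, C8a; rings A, B, C). 4-(Methoxymethoxy)benzoic acid (3) is taken as a catalogue compound. MOM = methoxymethyl. All aryl vinyl ethers (5, 10, 11, 14, 17) are to be worked up under neutral or basic conditions and chromatographed on Et3N-deactivated silica.

**Route**

Step 1
Reactants: 1 phloroglucinol (benzene-1,3,5-triol)
Product: 2 3,5-bis(methoxymethoxy)phenol
Conditions: NaH (2.0 equiv), MOMCl (2.0 equiv), DMF, 0 °C to rt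
Reagents that add atoms: chloromethyl methyl ether, COCCl
Why: O-alkylation of the phenoxides (Williamson-type MOM acetal formation) with two equivalents of base and electrophile should give the bis-ether as the main component of a statistical mixture, separable by chromatography, with mono- and tris-ethers recycled.

Step 2
Reactants: 2 3,5-bis(methoxymethoxy)phenol; 3 4-(methoxymethoxy)benzoic acid
Product: 4 3,5-bis(methoxymethoxy)phenyl 4-(methoxymethoxy)benzoate
Conditions: EDC·HCl (1.2 equiv), DMAP (0.1 equiv), CH2Cl2, rt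
Reagents that add atoms: none
Why: Steglich esterification (carbodiimide activation, DMAP acyl transfer) should acylate the single free, unhindered phenol.

Step 3
Reactants: 4 3,5-bis(methoxymethoxy)phenyl 4-(methoxymethoxy)benzoate
Product: 5 1-({1-[4-(methoxymethoxy)phenyl]ethenyl}oxy)-3,5-bis(methoxymethoxy)benzene
Conditions: Cp2TiMe2 (2.5 equiv), toluene–THF, 70 °C, dark; filtration through basic Al2O3
Reagents that add atoms: dimethyltitanocene, C[Ti+2]C.c1cc[cH-]c1.c1cc[cH-]c1
Why: Petasis methylenation, in which thermally formed Cp2Ti=CH2 adds to the aryl ester carbonyl by [2+2] cycloaddition and cycloreversion, should give the 1,1-disubstituted aryl enol ether under non-acidic conditions that spare the MOM acetals.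

Step 4
Reactants: 6 3-methylbut-2-en-1-ol (prenol)
Product: 8 [(2R)-3,3-dimethyloxiran-2-yl]methyl 4-methylbenzenesulfonate, via epoxy alcohol 7 (not isolated)
Conditions: Ti(OiPr)4 (5 mol %), D-(−)-diisopropyl tartrate (7 mol %), t-BuOOH, 4 Å sieves, CH2Cl2, −20 °C; then P(OMe)3, Et3N, TsCl, DMAP (cat.), −10 °C
Reagents that add atoms: tert-butyl hydroperoxide, CC(C)(C)OO; 4-methylbenzenesulfonyl chloride, Cc1ccc(cc1)S(=O)(=O)Cl
Why: Sharpless asymmetric epoxidation with the D-(−)-tartrate ligand should set the (R) epoxide centre by reagent control, and in situ tosylation traps the volatile, water-soluble epoxy alcohol as a stable sulfonate whose enantiopurity can be raised by recrystallisation if needed.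

Step 5
Reactants: 5 1-({1-[4-(methoxymethoxy)phenyl]ethenyl}oxy)-3,5-bis(methoxymethoxy)benzene; 8 [(2R)-3,3-dimethyloxiran-2-yl]methyl 4-methylbenzenesulfonate
Product: 10 (3R)-3-{[2,6-bis(methoxymethoxy)-4-({1-[4-(methoxymethoxy)phenyl]ethenyl}oxy)phenyl]methyl}-2,2-dimethyloxirane, via aryllithium 9 (not isolated)
Conditions: n-BuLi (1.1 equiv), THF, 0 °C; then CuBr·SMe2 (10 mol %), 8, −30 °C to rt
Reagents that add atoms: none
Why: Directed ortho-lithiation should occur at the ring-A carbon flanked by two MOM ethers (cooperative direction), and copper-catalysed SN2 displacement of the primary sulfonate by the aryl nucleophile forms no bond at the hindered trisubstituted epoxide, so the (R) centre is carried over unchanged.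

Step 6
Reactants: 10 (3R)-3-{[2,6-bis(methoxymethoxy)-4-({1-[4-(methoxymethoxy)phenyl]ethenyl}oxy)phenyl]methyl}-2,2-dimethyloxirane
Product: 11 (2R)-1-[2,6-bis(methoxymethoxy)-4-({1-[4-(methoxymethoxy)phenyl]ethenyl}oxy)phenyl]-3-methylbut-3-en-2-ol
Conditions: Al(OiPr)3 (2 equiv), toluene, 110 °C; then H2O
Reagents that add atoms: none
Why: Aluminium-alkoxide-mediated isomerisation of an epoxide to an allylic alcohol removes a methyl proton with cleavage of the tertiary C–O bond, giving the 1,1-disubstituted alkene while the secondary C–O bond, and hence the (R) centre, is untouched.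

Step 7
Reactants: 11 (2R)-1-[2,6-bis(methoxymethoxy)-4-({1-[4-(methoxymethoxy)phenyl]ethenyl}oxy)phenyl]-3-methylbut-3-en-2-ol; 12 prenyl bromide (1-bromo-3-methylbut-2-ene)
Product: 14 (2R)-1-[2,6-bis(methoxymethoxy)-4-({1-[4-(methoxymethoxy)phenyl]ethenyl}oxy)-3-(3-methylbut-2-en-1-yl)phenyl]-3-methylbut-3-en-2-ol, via dilithio intermediate 13 (not isolated)
Conditions: n-BuLi (2.2 equiv), THF, −78 to 0 °C; CuBr·SMe2 (10 mol %), 12, −78 °C to rt; then H2O
Reagents that add atoms: none
Why: After deprotonation of the hydroxyl, a second directed ortho-lithiation should take place at one of the two equivalent ring-A positions between a MOM ether and the vinyloxy oxygen, and copper-catalysed SN2 allylation installs the prenyl group while the poorly nucleophilic lithium alkoxide stays unalkylated.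

Step 8
Reactants: 14 (2R)-1-[2,6-bis(methoxymethoxy)-4-({1-[4-(methoxymethoxy)phenyl]ethenyl}oxy)-3-(3-methylbut-2-en-1-yl)phenyl]-3-methylbut-3-en-2-ol
Product: 17 3-[(2R)-2-hydroxy-3-methylbut-3-en-1-yl]-2,4-bis(methoxymethoxy)-6-({1-[4-(methoxymethoxy)phenyl]ethenyl}oxy)-5-(3-methylbut-2-en-1-yl)benzaldehyde, via dilithio intermediate 15 (not isolated), via lithium hemiaminal alkoxide 16 (not isolated)
Conditions: n-BuLi (2.2 equiv), THF, −78 to 0 °C; DMF, −78 °C to rt; then H2O
Reagents that add atoms: N,N-dimethylformamide, CN(C)C=O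
Why: A third directed ortho-lithiation at the last ring-A C–H (between MOM ether and vinyloxy oxygen) followed by Bouveault-type formylation with DMF should give the aldehyde, which stays masked as the tetrahedral lithium hemiaminal until aqueous work-up.

Step 9
Reactants: 17 3-[(2R)-2-hydroxy-3-methylbut-3-en-1-yl]-2,4-bis(methoxymethoxy)-6-({1-[4-(methoxymethoxy)phenyl]ethenyl}oxy)-5-(3-methylbut-2-en-1-yl)benzaldehyde
Product: 18 (2S)-6-[(2R)-2-hydroxy-3-methylbut-3-en-1-yl]-5,7-bis(methoxymethoxy)-2-[4-(methoxymethoxy)phenyl]-8-(3-methylbut-2-en-1-yl)-2,3-dihydro-4H-chromen-4-one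
Conditions: [Rh(cod)Cl]2 (2.5 mol %), DTBM-SEGPHOS (5.5 mol %), NaB[3,5-(CF3)2C6H3]4 (5 mol %), THF, 60 °C
Reagents that add atoms: none
Why: Proposed new method: oxidative addition of the aldehyde C–H bond to the cationic monovalent rhodium–bisphosphine complex should give an acyl rhodium hydride that holds the tethered enol ether in a six-membered chelate; hydride insertion then places H on C2 and rhodium on the terminal carbon C3, and C–C reductive elimination from the seven-membered acyl(alkyl)rhodacycle forms the C3–C4 bond. The closest known reaction type is the rhodium-catalysed enantioselective intramolecular hydroacylation of 1,1-disubstituted alkenes in ortho-(2-substituted allyl)aryl aldehydes, which gives six-membered benzo- and hetero-fused ketones with a β-stereocentre; here the allylic CH2 is replaced by the ether oxygen O1. Ring C closes in a formal 6-endo-trig mode, both alkene carbons ending in the ring. The only new stereocentre, C2, is set in the hydride-insertion step by the chiral bisphosphine, which differentiates the diastereotopic faces of the enol ether; the ligand antipode that delivers 2S is to be fixed on a model aldehyde without the side chains, and the remote (R) carbinol is a spectator. The step needs anti-Markovnikov insertion (rhodium to CH2; the alternative would demand a tertiary alkyl-rhodium and a five-membered ketone), suppression of decarbonylation (the two ortho oxygens chelate the acyl hydride and the alkene is held intramolecularly) and chemoselectivity over the prenyl and isopropenyl alkenes, which sit meta to the acyl carbon on ring A and cannot reach it.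

Step 10
Reactants: 18 (2S)-6-[(2R)-2-hydroxy-3-methylbut-3-en-1-yl]-5,7-bis(methoxymethoxy)-2-[4-(methoxymethoxy)phenyl]-8-(3-methylbut-2-en-1-yl)-2,3-dihydro-4H-chromen-4-one
Product: 19 (2S)-5,7-dihydroxy-6-[(2R)-2-hydroxy-3-methylbut-3-en-1-yl]-2-(4-hydroxyphenyl)-8-(3-methylbut-2-en-1-yl)-2,3-dihydro-4H-chromen-4-one (CNP0257325.1)
Conditions: HCl (2 M) in MeOH–H2O (9:1), 40 °C
Reagents that add atoms: none
Why: Acid-catalysed acetal exchange with methanol (MOM cleavage) should free the three phenols under conditions mild enough to leave the prenyl group, the allylic alcohol and the C2 centre (no base, hence no retro-oxa-Michael opening of ring C) untouched.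

**Compound list**

1 | phloroglucinol (benzene-1,3,5-triol) | Oc1cc(O)cc(O)c1 | starting material
2 | 3,5-bis(methoxymethoxy)phenol | COCOc1cc(O)cc(OCOC)c1 | intermediate
3 | 4-(methoxymethoxy)benzoic acid | COCOc1ccc(cc1)C(O)=O | starting material
4 | 3,5-bis(methoxymethoxy)phenyl 4-(methoxymethoxy)benzoate | COCOc1ccc(cc1)C(=O)Oc1cc(OCOC)cc(OCOC)c1 | intermediate
5 | 1-({1-[4-(methoxymethoxy)phenyl]ethenyl}oxy)-3,5-bis(methoxymethoxy)benzene | C=C(Oc1cc(OCOC)cc(OCOC)c1)c1ccc(OCOC)cc1 | intermediate
6 | 3-methylbut-2-en-1-ol (prenol) | CC(C)=CCO | starting material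
7 | [(2R)-3,3-dimethyloxiran-2-yl]methanol (not isolated) | CC1(C)O[C@@H]1CO | intermediate
8 | [(2R)-3,3-dimethyloxiran-2-yl]methyl 4-methylbenzenesulfonate | CC1(C)O[C@@H]1COS(=O)(=O)c1ccc(C)cc1 | intermediate
9 | aryllithium of 5, lithium on the ring-A carbon between the two MOM ethers (not isolated) | C=C(Oc1cc(OCOC)c([Li])c(OCOC)c1)c1ccc(OCOC)cc1 | intermediate
10 | (3R)-3-{[2,6-bis(methoxymethoxy)-4-({1-[4-(methoxymethoxy)phenyl]ethenyl}oxy)phenyl]methyl}-2,2-dimethyloxirane | C=C(Oc1cc(OCOC)c(C[C@H]2OC2(C)C)c(OCOC)c1)c1ccc(OCOC)cc1 | intermediate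
11 | (2R)-1-[2,6-bis(methoxymethoxy)-4-({1-[4-(methoxymethoxy)phenyl]ethenyl}oxy)phenyl]-3-methylbut-3-en-2-ol | C=C(C)[C@H](O)Cc1c(OCOC)cc(OC(=C)c2ccc(OCOC)cc2)cc1OCOC | intermediate
12 | prenyl bromide (1-bromo-3-methylbut-2-ene) | CC(C)=CCBr | starting material
13 | dilithio intermediate of 11: lithium alkoxide, aryl lithium between MOM ether and vinyloxy oxygen (not isolated) | C=C(C)[C@H](O[Li])Cc1c(OCOC)c([Li])c(OC(=C)c2ccc(OCOC)cc2)cc1OCOC | intermediate
14 | (2R)-1-[2,6-bis(methoxymethoxy)-4-({1-[4-(methoxymethoxy)phenyl]ethenyl}oxy)-3-(3-methylbut-2-en-1-yl)phenyl]-3-methylbut-3-en-2-ol | C=C(C)[C@H](O)Cc1c(OCOC)c(CC=C(C)C)c(OC(=C)c2ccc(OCOC)cc2)cc1OCOC | intermediate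
15 | dilithio intermediate of 14: lithium alkoxide, aryl lithium at the last ring-A position (not isolated) | C=C(C)[C@H](O[Li])Cc1c(OCOC)c(CC=C(C)C)c(OC(=C)c2ccc(OCOC)cc2)c([Li])c1OCOC | intermediate
16 | lithium hemiaminal alkoxide from 15 and DMF (not isolated) | C=C(C)[C@H](O[Li])Cc1c(OCOC)c(CC=C(C)C)c(OC(=C)c2ccc(OCOC)cc2)c(C(O[Li])N(C)C)c1OCOC | intermediate
17 | 3-[(2R)-2-hydroxy-3-methylbut-3-en-1-yl]-2,4-bis(methoxymethoxy)-6-({1-[4-(methoxymethoxy)phenyl]ethenyl}oxy)-5-(3-methylbut-2-en-1-yl)benzaldehyde | C=C(C)[C@H](O)Cc1c(OCOC)c(CC=C(C)C)c(OC(=C)c2ccc(OCOC)cc2)c(C=O)c1OCOC | intermediate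
18 | (2S)-6-[(2R)-2-hydroxy-3-methylbut-3-en-1-yl]-5,7-bis(methoxymethoxy)-2-[4-(methoxymethoxy)phenyl]-8-(3-methylbut-2-en-1-yl)-2,3-dihydro-4H-chromen-4-one | C=C(C)[C@H](O)Cc1c(OCOC)c(CC=C(C)C)c2c(c1OCOC)C(=O)C[C@@H](c1ccc(OCOC)cc1)O2 | intermediate
19 | (2S)-5,7-dihydroxy-6-[(2R)-2-hydroxy-3-methylbut-3-en-1-yl]-2-(4-hydroxyphenyl)-8-(3-methylbut-2-en-1-yl)-2,3-dihydro-4H-chromen-4-one | C=C(C)[C@H](O)Cc1c(O)c(CC=C(C)C)c2c(c1O)C(=O)C[C@@H](c1ccc(O)cc1)O2 | target

**Step count and risks**

Total step count: 10. Longest linear sequence: 9 steps (steps 1 to 3 and 5 to 10; step 4 is a one-step branch).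

Steps most likely to fail:

1. Step 9 (key step). What may go wrong: decarbonylation of the acyl rhodium hydride before insertion, slow turnover of the doubly ortho-substituted aldehyde, erosion of the enol ether by traces of acid, redox isomerisation of the allylic alcohol, or weak facial discrimination in the hydride insertion. The fallback uses known chemistry (flavone formation by acylation of the enol ether, then asymmetric conjugate reduction); it sets out from 14 and comes back at 19. Compound 14 is silylated (Et3SiCl, imidazole) to triethylsilyl ether F1. Ortho-lithiation (n-BuLi) gives aryllithium F2, which is carboxylated with CO2 to benzoic acid F3. 1-Chloro-N,N,2-trimethylprop-1-en-1-amine converts this under neutral conditions into acid chloride F4, which acylates the CH2 terminus of the tethered enol ether (Friedel–Crafts-type acylation of an enol ether, six-membered ring) and loses HCl to 2,6-lutidine to give flavone F5. Copper hydride conjugate reduction with a chiral bisphosphine (Cu(OAc)2, DTBM-SEGPHOS antipode chosen on a model, polymethylhydrosiloxane, t-BuOH) sets C2 and should give O-silyl flavanone F6, which is taken through the conditions of step 10, where the silyl ether falls together with the MOM ethers, to reach 19.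

2. Step 5. What may go wrong: attack of the aryl nucleophile at sulfur or at the epoxide instead of SN2 displacement at CH2, sluggish coupling of the doubly ortho-substituted aryl metal, or opening of the epoxide by halide. The fallback sets out from 5 and comes back at 11. Aryllithium 9 is trapped with ethylene oxide to give arylethanol F7; Dess–Martin oxidation gives arylacetaldehyde F8; addition of isopropenylmagnesium bromide gives racemic allylic alcohol F9; a second Dess–Martin oxidation gives enone F10; Corey–Bakshi–Shibata reduction ((S)-2-methyl-CBS-oxazaborolidine, catecholborane, −78 °C), with the isopropenyl group acting as the large substituent, should deliver (R)-alcohol 11.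

3. Step 10. What may go wrong: acid-promoted cyclisation of the prenyl or isopropenyl group onto a neighbouring phenol, solvolysis of the allylic alcohol, or partial opening and reclosure of ring C with loss of configuration at C2. The fallback sets out from 18 and comes back at 19. Non-protic acetal cleavage with Me3SiOTf and 2,2'-bipyridyl (CH2Cl2, 0 °C) converts the aryl MOM ethers, and the carbinol, into trimethylsilyl ethers, giving per-silylated flavanone F11; stirring with water in THF at neutral pH removes the silyl groups and should give 19.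

Further compounds
F1 | step 9 | triethylsilyl ether of 14 | C=C(C)[C@H](O[Si](CC)(CC)CC)Cc1c(OCOC)c(CC=C(C)C)c(OC(=C)c2ccc(OCOC)cc2)cc1OCOC
F2 | step 9 | aryllithium of F1 at the last ring-A position | C=C(C)[C@H](O[Si](CC)(CC)CC)Cc1c(OCOC)c(CC=C(C)C)c(OC(=C)c2ccc(OCOC)cc2)c([Li])c1OCOC
F3 | step 9 | benzoic acid from F2 and CO2 | C=C(C)[C@H](O[Si](CC)(CC)CC)Cc1c(OCOC)c(CC=C(C)C)c(OC(=C)c2ccc(OCOC)cc2)c(C(=O)O)c1OCOC
F4 | step 9 | acid chloride of F3 | C=C(C)[C@H](O[Si](CC)(CC)CC)Cc1c(OCOC)c(CC=C(C)C)c(OC(=C)c2ccc(OCOC)cc2)c(C(=O)Cl)c1OCOC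
F5 | step 9 | 6-[(2R)-2-(triethylsilyloxy)-3-methylbut-3-en-1-yl]-5,7-bis(methoxymethoxy)-2-[4-(methoxymethoxy)phenyl]-8-prenyl-4H-chromen-4-one (flavone) | C=C(C)[C@H](O[Si](CC)(CC)CC)Cc1c(OCOC)c(CC=C(C)C)c2c(c1OCOC)C(=O)C=C(c1ccc(OCOC)cc1)O2
F6 | step 9 | O-triethylsilyl ether of 18, (2S)-flavanone | C=C(C)[C@H](O[Si](CC)(CC)CC)Cc1c(OCOC)c(CC=C(C)C)c2c(c1OCOC)C(=O)C[C@@H](c1ccc(OCOC)cc1)O2
F7 | step 5 | 2-[2,6-bis(methoxymethoxy)-4-({1-[4-(methoxymethoxy)phenyl]ethenyl}oxy)phenyl]ethanol | OCCc1c(OCOC)cc(OC(=C)c2ccc(OCOC)cc2)cc1OCOC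
F8 | step 5 | 2-[2,6-bis(methoxymethoxy)-4-({1-[4-(methoxymethoxy)phenyl]ethenyl}oxy)phenyl]acetaldehyde | O=CCc1c(OCOC)cc(OC(=C)c2ccc(OCOC)cc2)cc1OCOC
F9 | step 5 | racemic 1-[2,6-bis(methoxymethoxy)-4-({1-[4-(methoxymethoxy)phenyl]ethenyl}oxy)phenyl]-3-methylbut-3-en-2-ol | C=C(C)C(O)Cc1c(OCOC)cc(OC(=C)c2ccc(OCOC)cc2)cc1OCOC
F10 | step 5 | 1-[2,6-bis(methoxymethoxy)-4-({1-[4-(methoxymethoxy)phenyl]ethenyl}oxy)phenyl]-3-methylbut-3-en-2-one | C=C(C)C(=O)Cc1c(OCOC)cc(OC(=C)c2ccc(OCOC)cc2)cc1OCOC
F11 | step 10 | tetrakis(trimethylsilyl) ether of 19 (three phenols and the carbinol) | C=C(C)[C@H](O[Si](C)(C)C)Cc1c(O[Si](C)(C)C)c(CC=C(C)C)c2c(c1O[Si](C)(C)C)C(=O)C[C@@H](c1ccc(O[Si](C)(C)C)cc1)O2
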